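**Plan**

- Retrosynthetic cuts: the formyl group goes back to the methyl of an isopropenyl group; the angelate C–O bond and then the carbinol C–H bond go back to an aryl methyl ketone; the O1–C2 bond of the dihydrofuran ring is cut with return of the C3 acetyl to O1, giving an isomeric trans-2-aryl-3-isopropenyloxirane; the oxirane goes back to an (E)-1-aryl-1,3-diene; the aryl–vinyl bond goes back to a bromoarene and isoprene.
- Forward order: the benzene ring is bought; acetylation, Heck coupling and epoxidation build the chain; the dihydrofuran ring, the only ring made, closes in step 4; ketone reduction, angeloylation and allylic oxidation finish the side chains. The helpers are a temporary oxirane, an aryl acetate that becomes the C3 acetate, and the ketone and methyl oxidation levels, both adjusted after the ring is closed.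
- Enabling feature: C2 of the dihydrofuran ring is bonded to O1 and is allylic to the exocyclic C=CH2; C3 carries an acyloxy group cis to the alkenyl group; O1 and the C3 oxygen are 1,5-related through C7a–C3a–C3. The ring with its acetate is therefore an isomer of an aryl-acetate vinyl oxirane, which zerovalent palladium can open and re-close.
- Stereochemistry: C2 and C3 come from one catalytic asymmetric epoxidation and are relayed by double inversion at C2 (trans-oxirane to cis-dihydrofuran); the (R)-carbinol comes from a CBS reduction; the (Z)-alkene is bought with angelic acid.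

Key step: step 4

Remark: the target is read as (2S,3S) (2,3-cis) in the dihydrofuran ring, (R) at the benzylic carbinol and (Z) in the ester (an angelate); the L-fructose-derived Shi ketone (made from L-sorbose) is taken as an available catalyst.

**Route**

Step 1
Reactants: 1 1-(3-bromo-4-hydroxyphenyl)ethan-1-one
Product: 2 4-acetyl-2-bromophenyl acetate
Conditions: Ac2O, pyridine, CH2Cl2, 0 °C to rt
Reagents that add atoms: acetic anhydride, CC(=O)OC(C)=O
Why: O-acetylation of the phenol (acyl transfer) masks O1 so that the Heck step cannot turn into a Larock-type annulation, and places on O1 the acetyl group that is later handed to the C3 oxygen.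

Step 2
Reactants: 2 4-acetyl-2-bromophenyl acetate; 3 isoprene (2-methylbuta-1,3-diene)
Product: 4 4-acetyl-2-[(1E)-3-methylbuta-1,3-dien-1-yl]phenyl acetate
Conditions: Pd(OAc)2 (2 mol%), P(o-tol)3, Et3N, isoprene (5 equiv), MeCN, 100 °C, sealed tube
Reagents that add atoms: none
Why: Mizoroki–Heck reaction in which the aryl–palladium species adds to the unsubstituted vinyl terminus of isoprene and β-hydride elimination from the benzylic CH2 of the resulting allyl complex should give the conjugated (E)-diene, the usual outcome of aryl bromide–isoprene couplings with Et3N as base.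

Step 3
Reactants: 4 4-acetyl-2-[(1E)-3-methylbuta-1,3-dien-1-yl]phenyl acetate
Product: 5 4-acetyl-2-[(2S,3S)-3-(prop-1-en-2-yl)oxiran-2-yl]phenyl acetate
Conditions: L-fructose-derived Shi ketone (1,2:4,5-di-O-isopropylidene-β-L-erythro-2,3-hexodiulo-2,6-pyranose, 30 mol%), Oxone (2KHSO5·KHSO4·K2SO4), K2CO3, Bu4NHSO4, MeCN–dimethoxymethane/aq. Na2B4O7 buffer (pH about 10), 0 °C
Reagents that add atoms: potassium peroxymonosulfate (active part of Oxone), [K+].[O-]S(=O)(=O)OO
Why: Shi asymmetric epoxidation in which the chiral dioxirane should prefer the trans-disubstituted styrenyl alkene over the 1,1-disubstituted one (a poor substrate class for this ketone) and, through the spiro transition state, the L-fructose-derived ketone should give the (2S,3S)-oxirane, the mirror image of the (R,R) sense known for the D-fructose-derived ketone with (E)-alkenes, so that both future ring stereocentres are set here by catalyst control.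

Step 4
Reactants: 5 4-acetyl-2-[(2S,3S)-3-(prop-1-en-2-yl)oxiran-2-yl]phenyl acetate
Product: 8 (2S,3S)-5-acetyl-2-(prop-1-en-2-yl)-2,3-dihydro-1-benzofuran-3-yl acetate, via π-allylpalladium alkoxide 6 (not isolated), via π-allylpalladium phenoxide 7 (not isolated)
Conditions: Pd(PPh3)4 (5 mol%), THF, 0 °C, short reaction time
Reagents that add atoms: none
Why: Proposed new method: zerovalent palladium should ionise the allylic C2–O bond of the vinyl oxirane with inversion (release of the three-ring strain) to the π-allylpalladium alkoxide 6, whose benzylic alkoxide takes the acetyl group from the neighbouring aryl ester through a six-membered tetrahedral intermediate (1,5 O-to-O acyl shift), so that the C3 acetate of the target and the phenoxide 7 arise together, and the phenoxide then attacks the substituted allyl terminus anti to palladium. The closest known reaction types are the Pd-catalysed cyclisation of hydroxy vinyl epoxides to 2-alkenyl-3-hydroxy cyclic ethers with net retention and the Pd-catalysed [3+2] capture of vinyl-epoxide zwitterions by heterocumulenes, where the alkoxide first adds to an electrophile and the new anion then closes on the allyl unit. The dihydrofuran ring closes by 5-exo attack of O1 on C2 of the π-allyl unit (attack at the CH2 terminus would demand a seven-membered ring). C3 is not touched and keeps the configuration from step 3, and C2 is re-formed with overall retention by double inversion, which converts the trans (2S,3S)-oxirane into the cis (2S,3S)-dihydrobenzofuran. The step needs acyl transfer and ring closure to outrun π–σ–π face exchange at the CH2 terminus, hydride shift to the enone and loss of acetate from the ortho-acetoxybenzyl phenoxide; the intramolecular six-membered acyl shift, the five-membered closure on a cationic allyl complex at 0 °C and the para-acetyl group, which tames the phenoxide, are meant to secure this.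

Step 5
Reactants: 8 (2S,3S)-5-acetyl-2-(prop-1-en-2-yl)-2,3-dihydro-1-benzofuran-3-yl acetate
Product: 9 (2S,3S)-5-[(1R)-1-hydroxyethyl]-2-(prop-1-en-2-yl)-2,3-dihydro-1-benzofuran-3-yl acetate
Conditions: (S)-2-methyl-CBS-oxazaborolidine (20 mol%), catecholborane, toluene, −78 to −40 °C; pH 7 buffer work-up
Reagents that add atoms: none
Why: Corey–Bakshi–Shibata reduction in which the (S)-oxazaborolidine should deliver hydride to the face of the aryl methyl ketone that gives the (R)-carbinol (aryl as the large group, as with acetophenone), while catecholborane at low temperature leaves the alkene, the acetate and the remote ring stereocentres untouched.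

Step 6
Reactants: 9 (2S,3S)-5-[(1R)-1-hydroxyethyl]-2-(prop-1-en-2-yl)-2,3-dihydro-1-benzofuran-3-yl acetate; 10 angelic acid ((2Z)-2-methylbut-2-enoic acid)
Product: 12 (1R)-1-[(2S,3S)-3-acetoxy-2-(prop-1-en-2-yl)-2,3-dihydro-1-benzofuran-5-yl]ethyl (2Z)-2-methylbut-2-enoate, via angelic 2,4,6-trichlorobenzoic anhydride 11 (not isolated)
Conditions: 10, 2,4,6-trichlorobenzoyl chloride, Et3N, toluene, rt; then 9, toluene, 70 °C, no DMAP
Reagents that add atoms: none
Why: Yamaguchi-type esterification through the mixed anhydride without a nucleophilic catalyst should acylate the secondary alcohol with retention at the carbinol carbon and avoid the addition–elimination pathway that isomerises angelates to tiglates.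

Step 7
Reactants: 12 (1R)-1-[(2S,3S)-3-acetoxy-2-(prop-1-en-2-yl)-2,3-dihydro-1-benzofuran-5-yl]ethyl (2Z)-2-methylbut-2-enoate
Product: 14 (1R)-1-[(2S,3S)-3-acetoxy-2-(3-oxoprop-1-en-2-yl)-2,3-dihydro-1-benzofuran-5-yl]ethyl (2Z)-2-methylbut-2-enoate, via allylic alcohol 13 (not isolated)
Conditions: SeO2 (0.3 equiv), t-BuOOH (2 equiv), CH2Cl2, rt; then filtration and MnO2 (excess), CH2Cl2, rt
Reagents that add atoms: selenium dioxide, O=[Se]=O; tert-butyl hydroperoxide (terminal oxygen source), CC(C)(C)OO
Why: Riley-type allylic oxidation (ene reaction of SeO2 at the electron-rich 1,1-disubstituted alkene followed by a [2,3]-sigmatropic shift, the mode by which 2-isopropenyl-2,3-dihydrobenzofurans are hydroxylated at the methyl group) and MnO2 oxidation of the resulting primary allylic alcohol should give the 2-substituted acrolein without touching the electron-poor angelate alkene or any stereocentre.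

**Compound list**

1 | 1-(3-bromo-4-hydroxyphenyl)ethan-1-one | CC(=O)c1ccc(O)c(Br)c1 | starting material
2 | 4-acetyl-2-bromophenyl acetate | CC(=O)Oc1ccc(C(C)=O)cc1Br | intermediate
3 | isoprene (2-methylbuta-1,3-diene) | C=CC(C)=C | starting material
4 | 4-acetyl-2-[(1E)-3-methylbuta-1,3-dien-1-yl]phenyl acetate | CC(=O)Oc1ccc(C(C)=O)cc1/C=C/C(C)=C | intermediate
5 | 4-acetyl-2-[(2S,3S)-3-(prop-1-en-2-yl)oxiran-2-yl]phenyl acetate (trans-oxirane) | CC(=O)Oc1ccc(C(C)=O)cc1[C@@H]2O[C@H]2C(C)=C | intermediate
6 | π-allylpalladium alkoxide from 5 (palladium anti to the departed oxygen; shown in its η1 form at C2, phosphine ligands left out) | CC(=O)Oc1ccc(C(C)=O)cc1[C@H]([O-])[C@H]([Pd+])C(C)=C | intermediate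
7 | π-allylpalladium phenoxide after acetyl shift to the benzylic oxygen (same depiction) | [O-]c1ccc(C(C)=O)cc1[C@H](OC(C)=O)[C@H]([Pd+])C(C)=C | intermediate
8 | (2S,3S)-5-acetyl-2-(prop-1-en-2-yl)-2,3-dihydro-1-benzofuran-3-yl acetate (2,3-cis) | C=C(C)[C@@H]1Oc2ccc(C(C)=O)cc2[C@@H]1OC(C)=O | intermediate
9 | (2S,3S)-5-[(1R)-1-hydroxyethyl]-2-(prop-1-en-2-yl)-2,3-dihydro-1-benzofuran-3-yl acetate | C=C(C)[C@@H]1Oc2ccc([C@@H](C)O)cc2[C@@H]1OC(C)=O | intermediate
10 | angelic acid, (2Z)-2-methylbut-2-enoic acid | C/C=C(/C)C(=O)O | starting material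
11 | (2Z)-2-methylbut-2-enoic 2,4,6-trichlorobenzoic anhydride | C/C=C(/C)C(=O)OC(=O)c1c(Cl)cc(Cl)cc1Cl | intermediate
12 | (1R)-1-[(2S,3S)-3-acetoxy-2-(prop-1-en-2-yl)-2,3-dihydro-1-benzofuran-5-yl]ethyl (2Z)-2-methylbut-2-enoate | C=C(C)[C@@H]1Oc2ccc([C@@H](C)OC(=O)/C(C)=C\C)cc2[C@@H]1OC(C)=O | intermediate
13 | (1R)-1-[(2S,3S)-3-acetoxy-2-(3-hydroxyprop-1-en-2-yl)-2,3-dihydro-1-benzofuran-5-yl]ethyl (2Z)-2-methylbut-2-enoate | C=C(CO)[C@@H]1Oc2ccc([C@@H](C)OC(=O)/C(C)=C\C)cc2[C@@H]1OC(C)=O | intermediate
14 | (1R)-1-[(2S,3S)-3-acetoxy-2-(3-oxoprop-1-en-2-yl)-2,3-dihydro-1-benzofuran-5-yl]ethyl (2Z)-2-methylbut-2-enoate | C=C(C=O)[C@@H]1Oc2ccc([C@@H](C)OC(=O)/C(C)=C\C)cc2[C@@H]1OC(C)=O | target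

**Step count and risks**

Total step count: 7. Longest linear sequence: 7 steps (from 1; 3 and 10 are bought).

Steps most likely to fail:

Step 4 (bears the label). The acyl shift may lag behind collapse of the zwitterion (hydride shift to the enone, closure to a 2,5-dihydrofuran). Face exchange of the allyl complex, or re-ionisation of the allyl aryl ether formed, may leak the trans diastereomer. The fallback uses known chemistry and sets out from 5. The aryl acetate is cleaved with pyrrolidine in CH2Cl2 at 0 °C to give 1-{4-hydroxy-3-[(2S,3S)-3-(prop-1-en-2-yl)oxiran-2-yl]phenyl}ethan-1-one F1. This phenol is treated at once with Pd(PPh3)4 in THF, the established cyclisation of hydroxy vinyl epoxides with net retention, and should give 1-[(2S,3S)-3-hydroxy-2-(prop-1-en-2-yl)-2,3-dihydro-1-benzofuran-5-yl]ethan-1-one F2. Acetylation (Ac2O, pyridine, 0 °C) comes back to the route at 8.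

Step 3. Site selectivity between the two alkenes of the diene may be poor (epoxidation at the 1,1-disubstituted alkene or double epoxidation), and the aryl acetate may hydrolyse in the basic buffer. The fallback sets out from 2. Mizoroki–Heck coupling with 2-methylbut-3-en-2-ol (Pd(OAc)2, P(o-tol)3, Et3N, MeCN, 90 °C) should give 4-acetyl-2-[(1E)-3-hydroxy-3-methylbut-1-en-1-yl]phenyl acetate F3, which holds only the styrenyl alkene. Shi epoxidation with the same L-fructose-derived ketone, in a shorter run, should give 4-acetyl-2-[(2S,3R)-3-(2-hydroxypropan-2-yl)oxiran-2-yl]phenyl acetate F4; the spatial sense is the same and the descriptor changes by priority only. Dehydration of the tertiary alcohol with Burgess reagent (toluene, 50 °C) comes back to the route at 5.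

Step 7. The oxidant may attack the angelate (allylic oxidation or Z-to-E isomerisation), and the acidic selenium species may ionise the electron-rich benzylic ester. The fallback sets out from 8 and moves the allylic oxidation to the robust ketone stage. SeO2/t-BuOOH in CH2Cl2 should give (2S,3S)-5-acetyl-2-(3-hydroxyprop-1-en-2-yl)-2,3-dihydro-1-benzofuran-3-yl acetate F5. Silylation (TBSCl, imidazole, DMF) gives (2S,3S)-5-acetyl-2-{3-[(tert-butyldimethylsilyl)oxy]prop-1-en-2-yl}-2,3-dihydro-1-benzofuran-3-yl acetate F6. CBS reduction as in step 5 gives (2S,3S)-2-{3-[(tert-butyldimethylsilyl)oxy]prop-1-en-2-yl}-5-[(1R)-1-hydroxyethyl]-2,3-dihydro-1-benzofuran-3-yl acetate F7. Acylation with the mixed anhydride 11 as in step 6 gives (1R)-1-[(2S,3S)-3-acetoxy-2-{3-[(tert-butyldimethylsilyl)oxy]prop-1-en-2-yl}-2,3-dihydro-1-benzofuran-5-yl]ethyl (2Z)-2-methylbut-2-enoate F8. Desilylation with HF·pyridine in THF comes back to the route at 13, which is oxidised with MnO2 as in the second stage of step 7.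

**Further compounds**

F1 | step 4 | 1-{4-hydroxy-3-[(2S,3S)-3-(prop-1-en-2-yl)oxiran-2-yl]phenyl}ethan-1-one | CC(=O)c1ccc(O)c(c1)[C@@H]2O[C@H]2C(C)=C
F2 | step 4 | 1-[(2S,3S)-3-hydroxy-2-(prop-1-en-2-yl)-2,3-dihydro-1-benzofuran-5-yl]ethan-1-one | C=C(C)[C@@H]1Oc2ccc(C(C)=O)cc2[C@@H]1O
F3 | step 3 | 4-acetyl-2-[(1E)-3-hydroxy-3-methylbut-1-en-1-yl]phenyl acetate | CC(=O)Oc1ccc(C(C)=O)cc1/C=C/C(C)(C)O
F4 | step 3 | 4-acetyl-2-[(2S,3R)-3-(2-hydroxypropan-2-yl)oxiran-2-yl]phenyl acetate | CC(=O)Oc1ccc(C(C)=O)cc1[C@@H]2O[C@H]2C(C)(C)O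
F5 | step 7 | (2S,3S)-5-acetyl-2-(3-hydroxyprop-1-en-2-yl)-2,3-dihydro-1-benzofuran-3-yl acetate | C=C(CO)[C@@H]1Oc2ccc(C(C)=O)cc2[C@@H]1OC(C)=O
F6 | step 7 | (2S,3S)-5-acetyl-2-{3-[(tert-butyldimethylsilyl)oxy]prop-1-en-2-yl}-2,3-dihydro-1-benzofuran-3-yl acetate | C=C(CO[Si](C)(C)C(C)(C)C)[C@@H]1Oc2ccc(C(C)=O)cc2[C@@H]1OC(C)=O
F7 | step 7 | (2S,3S)-2-{3-[(tert-butyldimethylsilyl)oxy]prop-1-en-2-yl}-5-[(1R)-1-hydroxyethyl]-2,3-dihydro-1-benzofuran-3-yl acetate | C=C(CO[Si](C)(C)C(C)(C)C)[C@@H]1Oc2ccc([C@@H](C)O)cc2[C@@H]1OC(C)=O
F8 | step 7 | (1R)-1-[(2S,3S)-3-acetoxy-2-{3-[(tert-butyldimethylsilyl)oxy]prop-1-en-2-yl}-2,3-dihydro-1-benzofuran-5-yl]ethyl (2Z)-2-methylbut-2-enoate | C=C(CO[Si](C)(C)C(C)(C)C)[C@@H]1Oc2ccc([C@@H](C)OC(=O)/C(C)=C\C)cc2[C@@H]1OC(C)=O
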